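(All runs come from a simulation from invented constants; noise was put on by code.)

When, within 2.5 h, did target stand highest in this flask, and how high, in percent of the starting material charged?

| flask | starting material | second substrate | free catalyst | remark | time |
|---|---|---|---|---|---|
| alpha | 10 mM | 10 mM | 10 µM | the very flask that is asked about, followed so far |  |
| flask | 10 mM | 10.0 mM | 10 µM |  | 2.5 h |

alpha run (percent of the starting material charged)

| time / min | target / % |
|---|---|
| 0.833 | 7.8 |
| 2.50 | 9.8 |
| 8.00 | 4.8 |
| 25.0 | 0 |
| 80.0 | 0.3 |

(each reading ± 0.5 percentage points)

Alpha is this same flask followed so far, so I read its curve directly. Did the limit matter? Alpha's highest reading came at 2.50 min, far earlier than 2.5 h, so I looked at the first minutes.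

What held the top so low? At the top, target is made as fast as it is used (its quasi-steady state), so its height is the making rate times a lifetime. I took the mean rise to the first reading, 0.0936 min⁻¹ of the charge, as the making rate. Dividing alpha's top reading by it gave 1.05 min, the lifetime of target at the crossing. This is rough, since each reading scatters by 0.5 percentage points and target was already being lost during that rise.

When is the crossing reached? A rise comes within 10.0% of its level in 2.3 lifetimes, so I expected the top near 2.41 min, close to alpha's reading at 2.50 min.

The forecast gave 10% at 2.2 min, a slightly earlier time than mine, reasoning that “A low peak with such a fast rise suggests target is consumed faster than it forms.”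

The flask gave 10.2% at 2.45 min, as forecast.

    catalyst intermediate B → free catalyst + second product (k = 62.0 s⁻¹)
    second substrate + free catalyst ⇌ catalyst intermediate B (K = 69.0 L mol⁻¹, k = 1100 L mol⁻¹ s⁻¹)
    starting material + free catalyst ⇌ catalyst intermediate A (K = 390 L mol⁻¹, k = 2000 L mol⁻¹ s⁻¹)
    catalyst intermediate A → free catalyst + target (k = 4.60 s⁻¹)
    starting material + target → side product (k = 1.20 L mol⁻¹ s⁻¹)
    target → over-reaction product (k = 0.0160 s⁻¹)

So this flask is worth stopping near 2.45 min: at 0.0537 h, a little after the top, making over using stood at 0.953. The top came after 2.33 of my rough lifetimes of 1.05 min. The longest time allowed is 143 of those lifetimes, and at 2.50 h target stands at 0%.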